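# Proposed synthesis of (2E)-1-[(2S)-4,6-dihydroxy-2-(2-hydroxypropan-2-yl)-2,3-dihydro-1-benzofuran-5-yl]-3-(4-hydroxyphenyl)prop-2-en-1-one (16)

## The problem

The target 16 is a 2',6'-dihydroxychalcone whose ring A is fused to a 2,3-dihydrofuran. Ring A is a 1,3,5-trioxygenated benzene (O1 on C7a, hydroxyls on C4 and C6) with carbon substituents at C3a and C5 and hydrogen only at C7, so three similar oxygens must be told apart and the cinnamoyl group must go to C5, not C7. The only stereocenter is C2 (S), which carries the 2-hydroxypropan-2-yl group; nothing else in the molecule can relay chirality to it, so it must come from a catalyst or a chiral building block. Once set, C2 is a non-benzylic ether carbon and cannot epimerise, but the neighbouring tertiary carbinol can ionise in strong acid and lead to dehydration or ring expansion to a chromanol. The free chalcone is the most fragile part: a hydroxyl ortho to the enone carbonyl closes to a flavanone by oxa-Michael addition in base or hot acid, so the enone should appear late and be unmasked gently. The feature that opens the route is C3: it is a benzylic carbon on C3a between the oxygenated carbons C4 and C7a, which is the position of the formyl carbon of 2,4,6-trihydroxybenzaldehyde 1, and C2 is an ether carbon whose C–H bonds lie 1,5 to C3. A carbene at C3 can therefore form C2–C3 by C–H functionalisation and close the dihydrofuran ring with the complete side chain already attached.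

## Retrosynthesis

**16 to 15.** The last operation should only uncover hydroxyl groups. Cutting the three O–CH2OCH3 bonds of 16 leads to the tris(methoxymethyl) ether 15. Methoxymethyl is preferred to benzyl, whose hydrogenolysis would endanger the enone, and to silyl on ring A, whose fluoride cleavage gives phenoxides that close to the flavanone. The two ring-A acetals are also needed in the step before. The forward reaction must be a mild acetal exchange that spares the enone, C2 and the tertiary carbinol.

**15 to 10 and 13.** The C5–C(=O) bond is cut, which removes ring B and the enone in one stroke and leaves the dihydrobenzofuran 10 and the cinnamic Weinreb amide 13. The neighbouring cut at Cα=Cβ (aldol condensation) would need an acetyl group at C5 first and costs a step; it is kept as a reserve. A Friedel–Crafts acylation of the free diphenol offers no control between C5 and C7. The forward reaction is a directed metalation of 10 to the aryllithium 14, which has to occur between the two methoxymethoxy groups, followed by clean 1,2-acyl transfer with retention of the E double bond.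

**13 to 12 to 11.** The O–CH2OCH3 bond and then the amide C–N bond are cut, which leads through the phenolic amide 12 to p-coumaric acid 11. The E double bond is bought, not made.

**10 to 9 to 8.** This is an exchange of protecting groups: the methoxymethyl ethers of 10 are traced to the diphenol 9 and this to the bis(triisopropylsilyl) ether 8. The exchange costs two steps and is accepted for a mechanistic reason. An OCH2OCH3 group ortho to the carbene carbon would place a doubly activated C–H bond 1,5 to it and compete in the key step, whereas a silyl ether has no hydrogen in that position. Silyl ethers, on the other hand, do not direct the later metalation.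

**8 to 6 (through 7).** The C2–C3 bond is cut, which opens the dihydrofuran ring to the aryldiazomethane 7 and its stable precursor, the sulfonylhydrazone 6. The neighbouring cut at O1–C2 would need a C-prenylated trioxygenated arene and a separate asymmetric oxidation. A cut at C3–C3a would need an aryl halide placed among three oxygens. The C2–C3 cut uses the formyl carbon that the starting aldehyde already has and makes every bond to ring A a bought one. It asks of the forward reaction site-selective hydrogen abstraction from one OCH2 group and catalyst-controlled formation of the C2 stereocenter; a cobalt complex Co(Por*) of a D2-symmetric chiral amidoporphyrin Por* is meant to deliver both.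

**6 to 4 and 5; 4 to 2 and 3; 2 to 1.** The C=N bond is cut to the aldehyde 4 and 4-methylbenzenesulfonohydrazide 5. The aryl O–CH2 bond of 4 is cut to the phenol 2 and 2,2-dimethyloxirane 3, which brings C2 together with the finished tertiary carbinol. The two O–Si bonds of 2 are cut to 2,4,6-trihydroxybenzaldehyde 1. Chelation of one ortho hydroxyl to the formyl group is what distinguishes the three oxygens, and the forward steps must respect it.

## Roads not taken

**Alternative 1: carbonylative Heck assembly of the chalcone.** The cut removes both bonds of the carbonyl carbon, C5–C(=O) and C(=O)–Cα. In the forward step zerovalent palladium would insert into the C–I bond of 2-[(2S)-5-iodo-4,6-bis(methoxymethoxy)-2,3-dihydro-1-benzofuran-2-yl]propan-2-ol A2. The arylpalladium would take up carbon monoxide A4, the aroylpalladium would add to 1-ethenyl-4-(methoxymethoxy)benzene A3, and β-hydride elimination would release the E-enone A1. A1 is identical with compound 15.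

- Merits: it is convergent, needs no acyl donor to be prepared, and exposes the enone to no organolithium.
- Weak points: it forms no ring and no stereocenter, so the dihydrofuran and C2 still have to come from elsewhere. A2 would be made from 10 by the same C5 metalation that the chosen plan uses, quenched with an iodine source. A di-ortho-alkoxy aroylpalladium is hindered toward insertion of A3, and direct Heck coupling of A2 with A3 without uptake of A4 can compete. A4 is a toxic gas that has to be handled under pressure, and A3 has to be prepared as well.
- Comparison: as an endgame it costs two steps from 10 against one step plus two for 13, so it is no shorter. It is gentler on the enone. The chosen plan sets against this a one-flask metalation and acylation, and it addresses the core, which this road does not.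

**Alternative 2: asymmetric Larock heteroannulation with isoprene.** The cuts are C3–C3a and O1–C2. Zerovalent palladium with a chiral ligand would insert into the C–I bond of 2-iodo-3,5-bis(methoxymethoxy)phenol A5. The aryl group would add to the unsubstituted vinyl terminus of isoprene A6, and the phenol oxygen would attack the internal carbon of the π-allyl complex to give (2S)-4,6-bis(methoxymethoxy)-2-(prop-1-en-2-yl)-2,3-dihydro-1-benzofuran A7.

- Merits: two bonds, the ring and the stereocenter are made in one step; the reaction type is established for 2-isopropenyl dihydrobenzofurans; the methoxymethyl ethers are already those needed for the metalation; A6 is a cheap bulk chemical.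
- Weak points: A5 must come from a symmetric triphenol by statistical double protection and an iodination that has to go ortho and not para to the free hydroxyl. Its iodide is flanked on both sides and very electron-rich. A6 is volatile and has to be used in excess. A7 still needs a Markovnikov hydration to reach 10.
- Comparison: on step count this road is probably shorter by about two steps to 10, and its enantioselective precedent is closer to the ring system wanted here. The chosen plan sets against this a deterministic differentiation of the three oxygens by chelation, a tertiary carbinol delivered complete by the epoxide 3, and no hindered aryl iodide.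

**Alternative 3: Catellani annulation with a chiral epoxide.** The cuts are C3–C3a and C7a–O1. Under palladium catalysis with norbornene A11 as mediator, 1-iodo-3,5-bis(methoxymethoxy)benzene A8 would be alkylated at an ortho C–H by the CH2 carbon of 2-[(2S)-oxiran-2-yl]propan-2-ol A9. The alkoxide set free would then couple at the former C–I carbon to give 2-[(2S)-4,6-bis(methoxymethoxy)-2,3-dihydro-1-benzofuran-2-yl]propan-2-ol A10. A10 is identical with compound 10.

- Merits: this is the shortest conceivable access to 10. The stereocenter is taken unchanged from A9, so no enantioselective catalysis is needed, and A8 is symmetric, so the two ortho positions are equivalent.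
- Weak points: A8 has no ortho substituent, so a second ortho alkylation or products that retain A11 can compete with ring closure. The C–H to be palladated lies between the iodide and an acetal oxygen. A9 carries a bulky tertiary carbinol on the epoxide carbon next to the reacting CH2 and brings a second free hydroxyl. A9 itself has to be made in enantiopure form.
- Comparison: this road is clearly better in step count and in the certainty of absolute configuration. The chosen plan sets against it a single predictable reaction site (the only hydrogen 1,5 to the carbene carbon) and a reaction type already shown on ortho-alkoxyaryl aldehyde hydrazones.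

Key step: step 4

## Route

Assumption: which antipode of the chiral amidoporphyrin gives the (2S) product cannot be predicted with confidence for this substrate. Both antipodes are accessible, and Por* denotes the one that gives (2S), to be assigned in a first experiment.

Por* is a D2-symmetric porphyrin with two 3,5-di-tert-butylphenyl meso groups and two 2,6-bis(2,2-dimethylcyclopropanecarboxamido)phenyl meso groups; Co(Por*) is its complex with divalent cobalt.

Step 1
Reactants: 1 2,4,6-trihydroxybenzaldehyde
Product: 2 2-hydroxy-4,6-bis(triisopropylsilyloxy)benzaldehyde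
Conditions: TIPSCl (2.1 equiv), imidazole (4 equiv), DMF, 0 °C to rt
Reagents that add atoms: chlorotriisopropylsilane, CC(C)[Si](Cl)(C(C)C)C(C)C
Why: Silyl ether formation with imidazole as base; the para hydroxyl and one ortho hydroxyl react, while the remaining ortho hydroxyl is held in a hydrogen bond to the formyl oxygen and stays free, as in the routine double etherification of this aldehyde.

Step 2
Reactants: 2 2-hydroxy-4,6-bis(triisopropylsilyloxy)benzaldehyde; 3 2,2-dimethyloxirane
Product: 4 2-(2-hydroxy-2-methylpropoxy)-4,6-bis(triisopropylsilyloxy)benzaldehyde
Conditions: K2CO3 (0.5 equiv), 3 (5 equiv), dry DMF, 70 °C, sealed tube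
Reagents that add atoms: none
Why: Carbonate forms the phenoxide, which opens the epoxide by SN2 attack at its unsubstituted CH2 carbon and so installs C2 with the complete tertiary carbinol; dry conditions and a moderate temperature are chosen to keep the aryl silyl ethers intact.

Step 3
Reactants: 4 2-(2-hydroxy-2-methylpropoxy)-4,6-bis(triisopropylsilyloxy)benzaldehyde; 5 4-methylbenzenesulfonohydrazide
Product: 6 N'-[(E)-[2-(2-hydroxy-2-methylpropoxy)-4,6-bis(triisopropylsilyloxy)phenyl]methylidene]-4-methylbenzenesulfonohydrazide
Conditions: 5 (1.05 equiv), MeOH–THF, 40 °C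
Reagents that add atoms: none
Why: Condensation of an aldehyde with a sulfonylhydrazide to the E-configured N-sulfonylhydrazone; the medium is close to neutral, so the silyl ethers and the tertiary alcohol are not affected.

Step 4
Reactants: 6 N'-[(E)-[2-(2-hydroxy-2-methylpropoxy)-4,6-bis(triisopropylsilyloxy)phenyl]methylidene]-4-methylbenzenesulfonohydrazide
Product: 8 2-[(2S)-4,6-bis(triisopropylsilyloxy)-2,3-dihydro-1-benzofuran-2-yl]propan-2-ol, via aryldiazomethane 7 (not isolated)
Conditions: Co(Por*) (3 mol %), Cs2CO3 (2 equiv), toluene, 40–60 °C, N2
Reagents that add atoms: none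
Why: Cs2CO3 deprotonates the sulfonylhydrazone and the anion loses 4-methylbenzenesulfinate (Bamford–Stevens reaction), releasing the aryldiazomethane 7 slowly; divalent cobalt in Co(Por*), a metal-centred radical, takes up 7, expels N2 and gives a benzylic radical at the future C3 that is bound to trivalent cobalt. This radical abstracts hydrogen from the OCH2 carbon by 1,5-hydrogen atom transfer, and the resulting α-alkoxyalkyl radical attacks the cobalt-bound carbon in a 5-exo-tet radical substitution that forms C2–C3, closes the dihydrofuran ring and returns divalent cobalt. The closest known reaction type is the cobalt-porphyrin metalloradical intramolecular C–H alkylation of ortho-alkoxyaryl and ortho-aminoaryl diazomethanes generated from aldehyde sulfonylhydrazones, which gives 2-substituted dihydrobenzofurans and indolines. The stereocenter C2 is set by the catalyst alone: the amide N–H groups and the chiral pockets of Por* hold the carbene radical and decide which enantiotopic hydrogen is removed and which face of the planar α-oxy radical bonds to C3. Site selectivity is needed between this OCH2 group and every other hydrogen; it is the only one 1,5 to the radical centre, the silyl ethers carry theirs one atom further out, and the tertiary O–H bond is too strong to be abstracted. Chemoselectivity against azine formation and carbene dimerisation rests on the slow heterogeneous release of 7, and the radical, non-electrophilic carbene is not expected to insert into the free O–H bond.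

Step 5
Reactants: 8 2-[(2S)-4,6-bis(triisopropylsilyloxy)-2,3-dihydro-1-benzofuran-2-yl]propan-2-ol
Product: 9 (2S)-2-(2-hydroxypropan-2-yl)-2,3-dihydro-1-benzofuran-4,6-diol
Conditions: TBAF (2.2 equiv), AcOH (2.2 equiv), THF, 0 °C
Reagents that add atoms: none
Why: Fluoride cleaves both aryl O–Si bonds, driven by the strong Si–F bond; acetic acid keeps the electron-rich, oxidation-prone diphenol protonated, and C2 and the tertiary carbinol are not involved.

Step 6
Reactants: 9 (2S)-2-(2-hydroxypropan-2-yl)-2,3-dihydro-1-benzofuran-4,6-diol
Product: 10 2-[(2S)-4,6-bis(methoxymethoxy)-2,3-dihydro-1-benzofuran-2-yl]propan-2-ol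
Conditions: MOMCl (2.3 equiv), iPr2NEt (3 equiv), CH2Cl2, 0 °C to rt
Reagents that add atoms: chloromethyl methyl ether, COCCl
Why: O-Alkylation of the two phenols by the chloromethyl ether under amine base gives the aryl methoxymethyl acetals; the hindered tertiary alcohol does not react at or below room temperature.

Step 7
Reactants: 11 p-coumaric acid, (2E)-3-(4-hydroxyphenyl)prop-2-enoic acid
Product: 12 (2E)-3-(4-hydroxyphenyl)-N-methoxy-N-methylprop-2-enamide
Conditions: MeNHOMe·HCl (1.2 equiv), EDC·HCl (1.2 equiv), HOBt (cat.), N-methylmorpholine (2.5 equiv), DMF, 0 °C to rt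
Reagents that add atoms: N,O-dimethylhydroxylamine hydrochloride, CNOC.Cl
Why: Carbodiimide amide coupling through the hydroxybenzotriazole active ester; the amine is far more nucleophilic than the phenol, and the E double bond is carried over from 11.

Step 8
Reactants: 12 (2E)-3-(4-hydroxyphenyl)-N-methoxy-N-methylprop-2-enamide
Product: 13 (2E)-N-methoxy-N-methyl-3-[4-(methoxymethoxy)phenyl]prop-2-enamide
Conditions: MOMCl (1.3 equiv), iPr2NEt (2 equiv), CH2Cl2, 0 °C to rt
Reagents that add atoms: chloromethyl methyl ether, COCCl
Why: Methoxymethylation of the phenol under amine base; it removes the acidic proton that would quench the aryllithium and, as a phenoxide, deactivate the amide.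

Step 9
Reactants: 10 2-[(2S)-4,6-bis(methoxymethoxy)-2,3-dihydro-1-benzofuran-2-yl]propan-2-ol; 13 (2E)-N-methoxy-N-methyl-3-[4-(methoxymethoxy)phenyl]prop-2-enamide
Product: 15 (2E)-1-[(2S)-2-(2-hydroxypropan-2-yl)-4,6-bis(methoxymethoxy)-2,3-dihydro-1-benzofuran-5-yl]-3-[4-(methoxymethoxy)phenyl]prop-2-en-1-one, via dilithiated arene 14 (not isolated)
Conditions: n-BuLi (2.2 equiv), THF, 0 °C; then 13 (1.2 equiv), −78 to 0 °C; aq NH4Cl
Reagents that add atoms: none
Why: Directed ortho-metalation followed by Weinreb ketone synthesis: the first equivalent of n-BuLi forms the lithium alkoxide, and the second removes the C5 proton, which lies between two chelating OCH2OCH3 groups and is more acidic than C7–H with only one such neighbour. The aryllithium 14 adds to the amide carbonyl to give a chelated tetrahedral intermediate that releases the E-enone only on work-up, so over-addition and attack on the product enone are excluded.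

Step 10
Reactants: 15 (2E)-1-[(2S)-2-(2-hydroxypropan-2-yl)-4,6-bis(methoxymethoxy)-2,3-dihydro-1-benzofuran-5-yl]-3-[4-(methoxymethoxy)phenyl]prop-2-en-1-one
Product: 16 (2E)-1-[(2S)-4,6-dihydroxy-2-(2-hydroxypropan-2-yl)-2,3-dihydro-1-benzofuran-5-yl]-3-(4-hydroxyphenyl)prop-2-en-1-one
Conditions: 3 M aq HCl, MeOH, rt
Reagents that add atoms: none
Why: Acid-catalysed acetal exchange with methanol removes all three methoxymethyl groups; at room temperature the oxa-Michael closure to the flavanone and ionisation of the tertiary carbinol should be slow, and the C2 stereocenter is not involved.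

## Compound list

1 | 2,4,6-trihydroxybenzaldehyde | O=Cc1c(O)cc(O)cc1O | starting material
2 | 2-hydroxy-4,6-bis(triisopropylsilyloxy)benzaldehyde | O=Cc1c(O)cc(O[Si](C(C)C)(C(C)C)C(C)C)cc1O[Si](C(C)C)(C(C)C)C(C)C | intermediate
3 | 2,2-dimethyloxirane | CC1(C)CO1 | starting material
4 | 2-(2-hydroxy-2-methylpropoxy)-4,6-bis(triisopropylsilyloxy)benzaldehyde | O=Cc1c(OCC(C)(C)O)cc(O[Si](C(C)C)(C(C)C)C(C)C)cc1O[Si](C(C)C)(C(C)C)C(C)C | intermediate
5 | 4-methylbenzenesulfonohydrazide | Cc1ccc(cc1)S(=O)(=O)NN | starting material
6 | N'-[(E)-[2-(2-hydroxy-2-methylpropoxy)-4,6-bis(triisopropylsilyloxy)phenyl]methylidene]-4-methylbenzenesulfonohydrazide | Cc1ccc(cc1)S(=O)(=O)N/N=C/c1c(OCC(C)(C)O)cc(O[Si](C(C)C)(C(C)C)C(C)C)cc1O[Si](C(C)C)(C(C)C)C(C)C | intermediate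
7 | 1-[2-(diazomethyl)-3,5-bis(triisopropylsilyloxy)phenoxy]-2-methylpropan-2-ol | [N-]=[N+]=Cc1c(OCC(C)(C)O)cc(O[Si](C(C)C)(C(C)C)C(C)C)cc1O[Si](C(C)C)(C(C)C)C(C)C | intermediate
8 | 2-[(2S)-4,6-bis(triisopropylsilyloxy)-2,3-dihydro-1-benzofuran-2-yl]propan-2-ol | CC(C)(O)[C@@H]1Cc2c(cc(O[Si](C(C)C)(C(C)C)C(C)C)cc2O[Si](C(C)C)(C(C)C)C(C)C)O1 | intermediate
9 | (2S)-2-(2-hydroxypropan-2-yl)-2,3-dihydro-1-benzofuran-4,6-diol | CC(C)(O)[C@@H]1Cc2c(cc(O)cc2O)O1 | intermediate
10 | 2-[(2S)-4,6-bis(methoxymethoxy)-2,3-dihydro-1-benzofuran-2-yl]propan-2-ol | CC(C)(O)[C@@H]1Cc2c(cc(OCOC)cc2OCOC)O1 | intermediate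
11 | p-coumaric acid, (2E)-3-(4-hydroxyphenyl)prop-2-enoic acid | OC(=O)/C=C/c1ccc(O)cc1 | starting material
12 | (2E)-3-(4-hydroxyphenyl)-N-methoxy-N-methylprop-2-enamide | CON(C)C(=O)/C=C/c1ccc(O)cc1 | intermediate
13 | (2E)-N-methoxy-N-methyl-3-[4-(methoxymethoxy)phenyl]prop-2-enamide | CON(C)C(=O)/C=C/c1ccc(OCOC)cc1 | intermediate
14 | lithium 2-[(2S)-5-lithio-4,6-bis(methoxymethoxy)-2,3-dihydro-1-benzofuran-2-yl]propan-2-olate | [Li]OC(C)(C)[C@@H]1Cc2c(cc(OCOC)c([Li])c2OCOC)O1 | intermediate
15 | (2E)-1-[(2S)-2-(2-hydroxypropan-2-yl)-4,6-bis(methoxymethoxy)-2,3-dihydro-1-benzofuran-5-yl]-3-[4-(methoxymethoxy)phenyl]prop-2-en-1-one | CC(C)(O)[C@@H]1Cc2c(cc(OCOC)c(C(=O)/C=C/c3ccc(OCOC)cc3)c2OCOC)O1 | intermediate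
16 | (2E)-1-[(2S)-4,6-dihydroxy-2-(2-hydroxypropan-2-yl)-2,3-dihydro-1-benzofuran-5-yl]-3-(4-hydroxyphenyl)prop-2-en-1-one | CC(C)(O)[C@@H]1Cc2c(cc(O)c(C(=O)/C=C/c3ccc(O)cc3)c2O)O1 | target

## Step count and least certain steps

Total steps: 10. Longest linear sequence: 8 (steps 1 to 6, 9 and 10); steps 7 and 8 prepare the amide 13 in a side branch.

**Step 4 (key step).** The diazo carbon is flanked by two ortho substituents, one of them a bulky silyloxy group, so uptake of 7 by the crowded cobalt centre may be slow and 7 may be lost to azine formation or carbene dimerisation. The hydrogen to be abstracted sits on a CH2 group next to a quaternary carbon and is activated by only one oxygen, so hydrogen transfer may lag behind these side paths. The enantioselectivity for an ether of this shape is unknown.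

The fallback sets out from 1 and comes back to the route at 10 by a different ring construction. Double methoxymethylation of 1 (MOMCl, iPr2NEt, CH2Cl2) should give 2-hydroxy-4,6-bis(methoxymethoxy)benzaldehyde F1. Rap–Stoermer condensation of this phenol aldehyde with chloroacetone (K2CO3, butanone, reflux) should give 1-[4,6-bis(methoxymethoxy)-1-benzofuran-2-yl]ethan-1-one F2. Addition of MeMgBr (THF, 0 °C) to the ketone should give 2-[4,6-bis(methoxymethoxy)-1-benzofuran-2-yl]propan-2-ol F3. Enantioselective hydrogenation of the furan double bond of this benzofuran should then give 10. The catalyst would be a chiral ruthenium N-heterocyclic carbene complex made from Ru(cod)(2-methylallyl)2, a C2-symmetric chiral imidazolinium salt and KOtBu under H2, with the antipode of the carbene ligand chosen to give (2S).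

**Step 2.** The chelated phenoxide is a weak nucleophile, and at the temperature needed the basic medium may cause loss or transfer of the silyl groups that lie ortho and para to the formyl group.

The fallback sets out from 2 and comes back to the route at 4. Alkylation of 2 with 3-bromo-2-methylprop-1-ene (K2CO3, acetone, rt) should give 2-[(2-methylprop-2-en-1-yl)oxy]-4,6-bis(triisopropylsilyloxy)benzaldehyde F4 under much milder conditions. Mukaiyama hydration of the 1,1-disubstituted alkene (Co(acac)2 cat., PhSiH3, O2, THF, rt) should then place the hydroxyl on the more substituted carbon and give 4.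

**Step 9.** The di-ortho-substituted aryllithium is hindered and strongly basic, so acyl transfer may be slow and conjugate addition to the enamide or base-induced N–O cleavage of the amide may intervene. Partial metalation at C7, guided by the lithium alkoxide and the ring oxygen, is a second, less likely failure that this fallback does not repair.

The fallback sets out from 13 and 10 and comes back to the route at 15. Reduction of 13 with iBu2AlH (THF, −78 °C) should give (2E)-3-[4-(methoxymethoxy)phenyl]prop-2-enal F5. The aryllithium 14, made from 10 as in step 9, should add 1,2 to this unhindered aldehyde to give (2E)-1-[(2S)-2-(2-hydroxypropan-2-yl)-4,6-bis(methoxymethoxy)-2,3-dihydro-1-benzofuran-5-yl]-3-[4-(methoxymethoxy)phenyl]prop-2-en-1-ol F6 as a mixture of carbinol epimers. Oxidation of this doubly activated alcohol with MnO2 (CH2Cl2, rt) should give 15.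

**Step 10.** Once the hydroxyls next to the carbonyl are free, acid may promote oxa-Michael ring closure to the flavanone. Prolonged acid may also ionise the tertiary carbinol, leading to dehydration or ring expansion.

The fallback sets out from 10 and comes back to the route at 16, with the enone made only after the phenols are free. The aryllithium 14 would be quenched with N-methoxy-N-methylacetamide to give 1-[(2S)-2-(2-hydroxypropan-2-yl)-4,6-bis(methoxymethoxy)-2,3-dihydro-1-benzofuran-5-yl]ethan-1-one F7. Acidic methanol should convert this ketone into 1-[(2S)-4,6-dihydroxy-2-(2-hydroxypropan-2-yl)-2,3-dihydro-1-benzofuran-5-yl]ethan-1-one F8; no enone is present at this stage, so no flavanone can form. Claisen–Schmidt condensation of this acetophenone with 4-hydroxybenzaldehyde in concentrated KOH (EtOH–H2O) keeps the product as a polyanion that cannot cyclise, and rapid cold acidification should release 16.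

## Further compounds

F1 | step 4 | 2-hydroxy-4,6-bis(methoxymethoxy)benzaldehyde | O=Cc1c(O)cc(OCOC)cc1OCOC
F2 | step 4 | 1-[4,6-bis(methoxymethoxy)-1-benzofuran-2-yl]ethan-1-one | CC(=O)c1cc2c(OCOC)cc(OCOC)cc2o1
F3 | step 4 | 2-[4,6-bis(methoxymethoxy)-1-benzofuran-2-yl]propan-2-ol | CC(C)(O)c1cc2c(OCOC)cc(OCOC)cc2o1
F4 | step 2 | 2-[(2-methylprop-2-en-1-yl)oxy]-4,6-bis(triisopropylsilyloxy)benzaldehyde | O=Cc1c(OCC(C)=C)cc(O[Si](C(C)C)(C(C)C)C(C)C)cc1O[Si](C(C)C)(C(C)C)C(C)C
F5 | step 9 | (2E)-3-[4-(methoxymethoxy)phenyl]prop-2-enal | O=C/C=C/c1ccc(OCOC)cc1
F6 | step 9 | (2E)-1-[(2S)-2-(2-hydroxypropan-2-yl)-4,6-bis(methoxymethoxy)-2,3-dihydro-1-benzofuran-5-yl]-3-[4-(methoxymethoxy)phenyl]prop-2-en-1-ol (both carbinol epimers) | CC(C)(O)[C@@H]1Cc2c(cc(OCOC)c(C(O)/C=C/c3ccc(OCOC)cc3)c2OCOC)O1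
F7 | step 10 | 1-[(2S)-2-(2-hydroxypropan-2-yl)-4,6-bis(methoxymethoxy)-2,3-dihydro-1-benzofuran-5-yl]ethan-1-one | CC(C)(O)[C@@H]1Cc2c(cc(OCOC)c(C(C)=O)c2OCOC)O1
F8 | step 10 | 1-[(2S)-4,6-dihydroxy-2-(2-hydroxypropan-2-yl)-2,3-dihydro-1-benzofuran-5-yl]ethan-1-one | CC(C)(O)[C@@H]1Cc2c(cc(O)c(C(C)=O)c2O)O1
A1 | alternative 1 | (2E)-1-[(2S)-2-(2-hydroxypropan-2-yl)-4,6-bis(methoxymethoxy)-2,3-dihydro-1-benzofuran-5-yl]-3-[4-(methoxymethoxy)phenyl]prop-2-en-1-one | CC(C)(O)[C@@H]1Cc2c(cc(OCOC)c(C(=O)/C=C/c3ccc(OCOC)cc3)c2OCOC)O1
A2 | alternative 1 | 2-[(2S)-5-iodo-4,6-bis(methoxymethoxy)-2,3-dihydro-1-benzofuran-2-yl]propan-2-ol | CC(C)(O)[C@@H]1Cc2c(cc(OCOC)c(I)c2OCOC)O1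
A3 | alternative 1 | 1-ethenyl-4-(methoxymethoxy)benzene | C=Cc1ccc(OCOC)cc1
A4 | alternative 1 | carbon monoxide | [C-]#[O+]
A5 | alternative 2 | 2-iodo-3,5-bis(methoxymethoxy)phenol | Oc1cc(OCOC)cc(OCOC)c1I
A6 | alternative 2 | isoprene, 2-methylbuta-1,3-diene | C=CC(C)=C
A7 | alternative 2 | (2S)-4,6-bis(methoxymethoxy)-2-(prop-1-en-2-yl)-2,3-dihydro-1-benzofuran | C=C(C)[C@@H]1Cc2c(cc(OCOC)cc2OCOC)O1
A8 | alternative 3 | 1-iodo-3,5-bis(methoxymethoxy)benzene | COCOc1cc(I)cc(OCOC)c1
A9 | alternative 3 | 2-[(2S)-oxiran-2-yl]propan-2-ol | CC(C)(O)[C@@H]1CO1
A10 | alternative 3 | 2-[(2S)-4,6-bis(methoxymethoxy)-2,3-dihydro-1-benzofuran-2-yl]propan-2-ol | CC(C)(O)[C@@H]1Cc2c(cc(OCOC)cc2OCOC)O1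
A11 | alternative 3 | norbornene, bicyclo[2.2.1]hept-2-ene | C1CC2CC1C=C2
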